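Before you rerun a neighbour of this flask at another charge, reckon this flask by hand: it takes a few lines and tells you what the rerun should show.

starting material 0.069 M; gas 3.8 mM (held); time 15 min

    starting material ⇌ reactive form (K1 = 0.92, k1 = 0.17 s⁻¹)
    reagent + reactive form ⇌ product (K2 = 160 M⁻¹, k2 = 140 M⁻¹ s⁻¹)
    gas ⇌ reagent, rate k3*(csat - [reagent]) (k3 = 34 s⁻¹, csat = 3.8 mM)

1. at 15 min, what has stopped the reaction, if anything has (it is still moving / forward and back rates have come level / all of the starting material has reacted)
2. product at 15 min, in percent of the starting material charged
3. reactive form at 15 min, in percent of the starting material charged
4. amount of product if the flask were left three thousand times as long, in percent of the starting material charged

- at the start none of reagent is dissolved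
- the reaction counts as stopped when no species that holds the starting material changes by six tenths of a point or more over the second half of the time
- run time (flask): 15 min

A pair of opposed steps relaxes at the sum of its forward and back constants. Starting material and reactive form therefore relax in 2.82 s. With reagent at saturation, the binding step is pseudo-first-order in reactive form and relaxes in 0.711 s. Both times are far shorter than the run, so my first answer is that forward and back rates are level in each step of this flask.

Level steps give proportions. Against one part of starting material stand 0.92 parts of reactive form, and each part of reactive form carries 0.608 parts of product. Add the parts and product holds 22.6 % of the charge. This is the product share, the fraction of the charge standing as product when both steps are level with reagent at saturation. Reactive form holds 37.1 %, and the charge cancels from both.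

That answer assumed saturation, so put it back in. In this flask, product at that share has taken up 4.10 times the reagent dissolved at saturation, so the gas has to refill the solution. Even with the whole charge as reactive form, the reaction's demand stands to the fastest refilling as 0.284 to one, so I estimate that, once the solution has first filled, reagent dips below saturation by less than that fraction while product forms. Once the binding step is level, net uptake stops and reagent returns to saturation. The second round therefore gives the same share, and waiting longer leaves it there.

The forecast says forward and back rates have come level, with 22.6 % product, 37.1 % reactive form and 22.6 % after the long wait, on the grounds that “the flask has reached equilibrium”.

The simulation reads forward and back rates have come level, with 22.6 % product, 37.1 % reactive form and 22.6 % after the long wait. Carry that share to the neighbour charged with 0.017 M of starting material. The charge cancels, so the share stays 22.6 %, while the estimate of the reagent's dip falls to 0.0700 of saturation and product at that share comes to 1.01 times the reagent dissolved at saturation. That neighbour gives 22.6 % product, 37.1 % reactive form and 40.3 % starting material at 15.0 min.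

(All constants belong to no real substance; no experiment stands behind them.)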